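## Retrosynthetic overview
1. The C5–OMe bond of ring A is cut last. It is made by a new carbonyl-directed C5–H methoxylation of 6,3',4',5'-tetramethoxyflavone with the oxygen electrophile MeO–N(SO2Ph)2. This position, between C4a and C6, is the crowded one that acylation of 3,4-dimethoxyphenol does not reach.
2. The tetramethoxyflavone comes from oxidative cyclisation of the 2'-hydroxychalcone (I2/DMSO), which forms the O1–C2 bond and the C2=C3 unsaturation.
3. The chalcone comes from Claisen–Schmidt condensation of 2'-hydroxy-5'-methoxyacetophenone with 3,4,5-trimethoxybenzaldehyde (C2–C3 bond, flavone numbering).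
4. MeO–N(SO2Ph)2 comes from MeONH2·HCl and PhSO2Cl.
5. Ring order: rings A and B are bought as arenes. Ring C is the only ring formed (step 2), before the final C–O bond.

Assumption: the target SMILES has no stereocentre, stereogenic axis or stereogenic double bond. The compound is achiral, so the single-enantiomer request needs no stereocontrol. The transient stereocentres in 3 and 5 are racemic and are destroyed within the same step.

## Route

Step 1
Reactants: 1 1-(2-hydroxy-5-methoxyphenyl)ethan-1-one; 2 3,4,5-trimethoxybenzaldehyde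
Product: 4 (E)-1-(2-hydroxy-5-methoxyphenyl)-3-(3,4,5-trimethoxyphenyl)prop-2-en-1-one, via aldol adduct 3 (not isolated)
Conditions: KOH (50 % aq., 5 equiv), EtOH, 0 °C to rt, 36 h; then dilute aq. HCl
Reagents that add atoms: none
Why: Claisen–Schmidt condensation, in which the methyl ketone enolate adds to the non-enolisable aldehyde and E1cB loss of water from 3 gives the conjugated enone as the thermodynamically favoured E isomer, with no stereocentre left.

Step 2
Reactants: 4 (E)-1-(2-hydroxy-5-methoxyphenyl)-3-(3,4,5-trimethoxyphenyl)prop-2-en-1-one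
Product: 6 flavone 6-methoxy-2-(3,4,5-trimethoxyphenyl)-4H-chromen-4-one, via flavanone 5 (not isolated)
Conditions: I2 (10 mol %), DMSO, 130 °C, 3 h
Reagents that add atoms: none
Why: Iodine-catalysed oxidative cyclisation of a 2'-hydroxychalcone, in which 6-endo oxa-Michael closure gives 5 and iodine-mediated dehydrogenation with DMSO as terminal oxidant forms ring C, while the aryl methyl ethers are inert.

Step 3
Reactants: 7 O-methylhydroxylamine hydrochloride; 8 benzenesulfonyl chloride (2.2 equiv)
Product: 10 N-methoxy-N-(phenylsulfonyl)benzenesulfonamide, via N-methoxybenzenesulfonamide 9 (not isolated)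
Conditions: Et3N (3.5 equiv), DMAP (10 mol %), CH2Cl2, 0 °C to rt, 12 h
Reagents that add atoms: 8 benzenesulfonyl chloride, O=S(=O)(Cl)c1ccccc1
Why: Twofold Hinsberg-type N-sulfonylation, in which the liberated alkoxyamine gives 9 and its acidic N–H is deprotonated by Et3N and sulfonylated again under DMAP catalysis.

Step 4
Reactants: 6 flavone 6-methoxy-2-(3,4,5-trimethoxyphenyl)-4H-chromen-4-one; 10 N-methoxy-N-(phenylsulfonyl)benzenesulfonamide
Product: 11 Cerosilin B, 5,6-dimethoxy-2-(3,4,5-trimethoxyphenyl)-4H-chromen-4-one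
Conditions: [Ru(O2CMes)2(p-cymene)] (10 mol %, Mes = 2,4,6-trimethylphenyl), 10 (1.5 equiv), ClCH2CH2Cl, 80 °C, 18 h, under argon
Reagents that add atoms: 10 N-methoxy-N-(phenylsulfonyl)benzenesulfonamide, CON(S(=O)(=O)c1ccccc1)S(=O)(=O)c1ccccc1
Why: Proposed new method: carbonyl-directed C5–H methoxylation of a flavone with an oxygen-electrophilic N–O reagent; the strongly Lewis-basic pyranone C4=O binds [Ru(O2CMes)2(p-cymene)] (divalent ruthenium), and carboxylate-assisted concerted metalation–deprotonation can reach only the peri C5–H through a five-membered chelate (C3–H would need a four-membered chelate and ring B is out of reach); the electron-rich Ru–aryl unit then attacks the methoxy oxygen of 10 in an SN2-type step, helped by sulfonyl-oxygen pre-coordination, and expels the very stable bis(sulfonyl)amide anion, because the two sulfonyl groups reverse the usual N–O polarity; C5–OMe reductive elimination from tetravalent ruthenium and proton transfer from MesCO2H close the cycle, and no single-electron oxidant or strong acid medium is present that could attack the two polymethoxyarenes; the closest known reaction types are ruthenium-catalysed carbonyl-directed C5–H hydroxylation of flavones with trivalent iodine oxidants and ortho-methoxylation of aryl–norbornyl palladacycles with N,N-bis(sulfonyl)methoxyamines.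

## Compound list
1 | 1-(2-hydroxy-5-methoxyphenyl)ethan-1-one (2'-hydroxy-5'-methoxyacetophenone) | CC(=O)c1cc(OC)ccc1O | starting material
2 | 3,4,5-trimethoxybenzaldehyde | COc1cc(C=O)cc(OC)c1OC | starting material
3 | aldol adduct, racemic 3-hydroxy-1-(2-hydroxy-5-methoxyphenyl)-3-(3,4,5-trimethoxyphenyl)propan-1-one (not isolated) | COc1ccc(O)c(C(=O)CC(O)c2cc(OC)c(OC)c(OC)c2)c1 | intermediate
4 | (E)-1-(2-hydroxy-5-methoxyphenyl)-3-(3,4,5-trimethoxyphenyl)prop-2-en-1-one | COc1ccc(O)c(C(=O)/C=C/c2cc(OC)c(OC)c(OC)c2)c1 | intermediate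
5 | flavanone, racemic 6-methoxy-2-(3,4,5-trimethoxyphenyl)chroman-4-one (not isolated) | COc1ccc2OC(c3cc(OC)c(OC)c(OC)c3)CC(=O)c2c1 | intermediate
6 | 6-methoxy-2-(3,4,5-trimethoxyphenyl)-4H-chromen-4-one (6,3',4',5'-tetramethoxyflavone) | COc1ccc2oc(-c3cc(OC)c(OC)c(OC)c3)cc(=O)c2c1 | intermediate
7 | O-methylhydroxylamine hydrochloride | CON.Cl | starting material
8 | benzenesulfonyl chloride | O=S(=O)(Cl)c1ccccc1 | starting material
9 | N-methoxybenzenesulfonamide (not isolated) | CONS(=O)(=O)c1ccccc1 | intermediate
10 | N-methoxy-N-(phenylsulfonyl)benzenesulfonamide | CON(S(=O)(=O)c1ccccc1)S(=O)(=O)c1ccccc1 | intermediate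
11 | Cerosilin B, 5,6-dimethoxy-2-(3,4,5-trimethoxyphenyl)-4H-chromen-4-one (achiral) | COc1cc(-c2cc(=O)c3c(OC)c(OC)ccc3o2)cc(OC)c1OC | target

## Step count and risks
Total step count: 4. Longest linear sequence: 3 steps (1 to 4 to 6 to 11). Step 3 is a one-step side branch that supplies 10.

**First, step 4 (the proposed new step).**
- C5 is flanked by the 6-OMe group, so ruthenation may be slow.
- The Ru–aryl unit may be too weak a nucleophile for oxygen transfer.
- It may instead reduce 10 by one electron, which would lead to radical attack at C8, para to the Ru–C bond.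
- A Ru–OMe species may lose formaldehyde by β-hydride elimination.
- The C–N bond may form in place of the C–O bond.

The fallback uses only known chemistry and needs no C–H metalation of the flavone. It sets out from 2 and comes back to the route at 11. Commercial 3,4-dimethoxyphenol is protected with MOMCl and iPr2NEt in CH2Cl2 to give 1,2-dimethoxy-4-(methoxymethoxy)benzene F1. Directed ortho-lithiation with n-BuLi in THF at 0 °C takes place at the position flanked by the OMOM and OMe groups and gives [2,3-dimethoxy-6-(methoxymethoxy)phenyl]lithium F2. This is acylated with N-methoxy-N-methylacetamide (dilute aq. HCl quench) to 1-[2,3-dimethoxy-6-(methoxymethoxy)phenyl]ethan-1-one F3. HCl in MeOH at 50 °C removes the MOM group and gives 1-(6-hydroxy-2,3-dimethoxyphenyl)ethan-1-one F4. Claisen–Schmidt condensation of F4 with 2 under the conditions of step 1 passes through racemic 3-hydroxy-1-(6-hydroxy-2,3-dimethoxyphenyl)-3-(3,4,5-trimethoxyphenyl)propan-1-one F5 and gives (E)-1-(6-hydroxy-2,3-dimethoxyphenyl)-3-(3,4,5-trimethoxyphenyl)prop-2-en-1-one F6. I2 (10 mol %) in DMSO at 130 °C then closes ring C through racemic 5,6-dimethoxy-2-(3,4,5-trimethoxyphenyl)chroman-4-one F7 and delivers 11.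

**Second, step 3.**
- The second sulfonylation of the weakly nucleophilic anion of 9 may stall.
- 10 may fragment under amine base by deprotonation of the OCH3 group with N–O cleavage.

The fallback builds both N–S bonds from nitrogen in a higher oxidation state and methylates last under neutral conditions. It sets out from 8 and comes back at 10. Compound 8 is reduced with Na2SO3 and NaHCO3 in water at 80 °C to sodium benzenesulfinate F8. Treatment of F8 with NaNO2 in dilute aq. HCl at 0 °C condenses two sulfinic acid units with nitrous acid and precipitates N-hydroxy-N-(phenylsulfonyl)benzenesulfonamide F9. O-Methylation of F9 with TMSCHN2 in toluene/MeOH at 0 °C gives 10.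

**Third, step 2.**
- Hot I2/DMSO may iodinate the electron-rich ring B.
- The reaction may stop at flavanone 5.
- Some aurone may form.

The fallback avoids any oxidation by using a Baker–Venkataraman sequence. It sets out from 1 and comes back at 6. Compound 1 is O-acylated with commercial 3,4,5-trimethoxybenzoyl chloride in pyridine to give 2-acetyl-4-methoxyphenyl 3,4,5-trimethoxybenzoate F10. KOH in pyridine at 50 °C brings about the O-to-C acyl shift to 1-(2-hydroxy-5-methoxyphenyl)-3-(3,4,5-trimethoxyphenyl)propane-1,3-dione F11. Catalytic H2SO4 in AcOH at 100 °C cyclodehydrates F11 to 6.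

## Further compounds
F1 | step 4 | 1,2-dimethoxy-4-(methoxymethoxy)benzene | COCOc1ccc(OC)c(OC)c1
F2 | step 4 | [2,3-dimethoxy-6-(methoxymethoxy)phenyl]lithium | [Li]c1c(OC)c(OC)ccc1OCOC
F3 | step 4 | 1-[2,3-dimethoxy-6-(methoxymethoxy)phenyl]ethan-1-one | CC(=O)c1c(OC)c(OC)ccc1OCOC
F4 | step 4 | 1-(6-hydroxy-2,3-dimethoxyphenyl)ethan-1-one | CC(=O)c1c(OC)c(OC)ccc1O
F5 | step 4 | racemic 3-hydroxy-1-(6-hydroxy-2,3-dimethoxyphenyl)-3-(3,4,5-trimethoxyphenyl)propan-1-one | COc1ccc(O)c(C(=O)CC(O)c2cc(OC)c(OC)c(OC)c2)c1OC
F6 | step 4 | (E)-1-(6-hydroxy-2,3-dimethoxyphenyl)-3-(3,4,5-trimethoxyphenyl)prop-2-en-1-one | COc1ccc(O)c(C(=O)/C=C/c2cc(OC)c(OC)c(OC)c2)c1OC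
F7 | step 4 | racemic 5,6-dimethoxy-2-(3,4,5-trimethoxyphenyl)chroman-4-one | COc1ccc2OC(c3cc(OC)c(OC)c(OC)c3)CC(=O)c2c1OC
F8 | step 3 | sodium benzenesulfinate | [Na+].[O-]S(=O)c1ccccc1
F9 | step 3 | N-hydroxy-N-(phenylsulfonyl)benzenesulfonamide | ON(S(=O)(=O)c1ccccc1)S(=O)(=O)c1ccccc1
F10 | step 2 | 2-acetyl-4-methoxyphenyl 3,4,5-trimethoxybenzoate | COc1ccc(OC(=O)c2cc(OC)c(OC)c(OC)c2)c(C(C)=O)c1
F11 | step 2 | 1-(2-hydroxy-5-methoxyphenyl)-3-(3,4,5-trimethoxyphenyl)propane-1,3-dione | COc1ccc(O)c(C(=O)CC(=O)c2cc(OC)c(OC)c(OC)c2)c1
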